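The cyclopentane is built by a one-pot dianion alkylation–conjugate addition; the two weakest points of the plan are that this step gives a racemate (resolved later through diastereomers, so half the material is lost) and that the trans ring fusion rests on a face-selective protonation in step 8.

Numbering: C1 is the methyl-bearing ring-fusion carbon, C2 and C3 the cyclopentane CH2 groups, C4 the isopropyl carbinol, C5 the ring-fusion CH, C6 the acyloxy carbon, C8/C9 the epoxide. The cyclopentane is cut at C2–C3 and C1–C5. The key step exploits C4, flanked by C3 and C5, as an acetoacetate ketone (C6 its ester carbon) and quaternary C1 as the β-carbon of a γ-bromo-β-methyl enoate: dianion alkylation (C3–C2) and 5-exo conjugate addition (C5–C1) build the ring in one pot from an acyclic precursor. The cycloheptene is closed later by metathesis at C8=C9; absolute configuration enters by reagent-controlled methallylation, after which the C1 epimer is removed.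

Key step: step 1

Remark (faces): α is the face of H5, O6 and the epoxide oxygen; β is the face of the C1 methyl and the C4 hydroxyl.
Remark (assumption): ethyl 4-bromo-3-methylbut-2-enoate is taken as a purchasable E/Z mixture; both isomers converge on 4 because C10 becomes a CH2 group, and the E isomer is drawn.

Step 1
Reactants: 1 ethyl acetoacetate; 2 ethyl (2E)-4-bromo-3-methylbut-2-enoate
Product: 4 rac-ethyl 2-(2-ethoxy-2-oxoethyl)-2-methyl-5-oxocyclopentane-1-carboxylate, via open-chain keto diester 3 (not isolated)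
Conditions: NaH, THF, 0 °C; n-BuLi, 0 °C; 2, −78 → 0 °C; EtOH, 50 °C; aq. NH4Cl
Reagents that add atoms: none
Why: The acetoacetate dianion is alkylated at its terminal carbon C3 by the primary allylic bromide of 2 (C3–C2), and the β-keto ester enolate that remains adds through C5 to the enoate β-carbon C1 (C1–C5), the new ester enolate being discharged by proton transfer from the more acidic C5–H, so that ethoxide in ethanol only has to shuttle protons. The closest known reaction type is the one-pot γ-alkylation and intramolecular Michael addition of β-keto ester dianions with 4-bromocrotonates, a formal anionic [3+2] annulation. The cyclopentane closes in the 5-exo-trig mode, which is allowed here because the nucleophile can react through its exocyclic ester enolate (enolexo). C1 becomes a quaternary stereocentre with no controlling element (racemate, resolved into diastereomers by the reagent-controlled step 6), and C5 is labile between two carbonyl groups and is made trigonal in step 2. The step needs γ- over α-alkylation (given by the dianion), substitution at CH2Br over attack on the hindered β,β-disubstituted enoate (favoured for the hard dianion at −78 °C) and C- over O-ring closure (the oxygen adduct forms reversibly, the C–C adduct is the thermodynamic sink).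

Step 2
Reactants: 4 rac-ethyl 2-(2-ethoxy-2-oxoethyl)-2-methyl-5-oxocyclopentane-1-carboxylate
Product: 5 rac-ethyl 2-[(tert-butyldimethylsilyl)oxy]-5-(2-ethoxy-2-oxoethyl)-5-methylcyclopent-1-ene-1-carboxylate
Conditions: TBSOTf, Et3N, CH2Cl2, 0 °C
Reagents that add atoms: tert-butyldimethylsilyl trifluoromethanesulfonate, CC(C)(C)[Si](C)(C)OS(=O)(=O)C(F)(F)F
Why: Soft enolisation and O-silylation (silyl enol ether formation) at the more acidic C5–H of the β-keto ester should give the conjugated enol ether, which masks the C4 ketone against hydride and carbanion reagents and makes C5 trigonal so that its epimers converge.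

Step 3
Reactants: 5 rac-ethyl 2-[(tert-butyldimethylsilyl)oxy]-5-(2-ethoxy-2-oxoethyl)-5-methylcyclopent-1-ene-1-carboxylate
Product: 6 rac-2-{3-[(tert-butyldimethylsilyl)oxy]-2-(hydroxymethyl)-1-methylcyclopent-2-en-1-yl}ethan-1-ol
Conditions: i-Bu2AlH (5 equiv), CH2Cl2, −78 → 0 °C; aq. KNaC4H4O6
Reagents that add atoms: none
Why: Ester reduction with i-Bu2AlH should take both the vinylogous carbonate ester and the saturated ester to primary alcohols, while the silyl enol ether is inert to hydride and the aluminium alkoxides are too weakly nucleophilic to take over the silyl group.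

Step 4
Reactants: 6 rac-2-{3-[(tert-butyldimethylsilyl)oxy]-2-(hydroxymethyl)-1-methylcyclopent-2-en-1-yl}ethan-1-ol
Product: 7 rac-2-[(tert-butyldimethylsilyl)oxy]-5-methyl-5-(2-oxoethyl)cyclopent-1-ene-1-carbaldehyde
Conditions: (COCl)2, DMSO, CH2Cl2, −78 °C; Et3N, −78 → 0 °C
Reagents that add atoms: none
Why: Swern oxidation should convert both primary alcohols into aldehydes under non-acidic conditions that leave the silyl enol ether intact, without touching the stereocentre.

Step 5
Reactants: 7 rac-2-[(tert-butyldimethylsilyl)oxy]-5-methyl-5-(2-oxoethyl)cyclopent-1-ene-1-carbaldehyde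
Product: 8 rac-2-[(tert-butyldimethylsilyl)oxy]-5-methyl-5-(prop-2-en-1-yl)cyclopent-1-ene-1-carbaldehyde
Conditions: Ph3PCH3Br, NaN(SiMe3)2, THF, 0 °C; 7 (1 equiv of ylide), −78 → −20 °C
Reagents that add atoms: methyltriphenylphosphonium bromide, C[P+](c1ccccc1)(c1ccccc1)c1ccccc1.[Br-]
Why: Wittig methylenation with one equivalent of ylide at low temperature should take the saturated aldehyde selectively, because the ring formyl group is a vinylogous silyl ester whose carbonyl is deactivated by conjugation with the enol ether oxygen.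

Step 6
Reactants: 8 rac-2-[(tert-butyldimethylsilyl)oxy]-5-methyl-5-(prop-2-en-1-yl)cyclopent-1-ene-1-carbaldehyde
Product: 9 (1S)-1-[(5R)-2-[(tert-butyldimethylsilyl)oxy]-5-methyl-5-(prop-2-en-1-yl)cyclopent-1-en-1-yl]-3-methylbut-3-en-1-ol
Conditions: (−)-B-methoxydiisopinocampheylborane, CH2=C(CH3)CH2MgCl, Et2O, −78 °C → rt; 8, −78 °C; HOCH2CH2NH2 work-up
Reagents that add atoms: 2-methylallylmagnesium chloride, CC(=C)C[Mg]Cl (delivered through (−)-B-(2-methylallyl)diisopinocampheylborane)
Why: Brown methallylation through a closed six-membered transition state should add the 2-methylallyl group to the si face of the aldehyde under reagent control (the borane from (+)-α-pinene), setting C6 as S in both enantiomers of 8, so that (5R)-8 gives 9 and (5S)-8 gives a diastereomer that is removed after step 7.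

Step 7
Reactants: 9 (1S)-1-[(5R)-2-[(tert-butyldimethylsilyl)oxy]-5-methyl-5-(prop-2-en-1-yl)cyclopent-1-en-1-yl]-3-methylbut-3-en-1-ol
Product: 10 (4S,8aR)-3-[(tert-butyldimethylsilyl)oxy]-6,8a-dimethyl-1,2,4,5,8,8a-hexahydroazulen-4-ol
Conditions: second-generation Grubbs catalyst (5 mol %), CH2Cl2, 40 °C
Reagents that add atoms: none
Why: Ring-closing metathesis should join the monosubstituted and the 1,1-disubstituted terminal alkenes to the trisubstituted C8=C9 bond of the seven-membered ring (necessarily Z), the tetrasubstituted silyl enol ether being inert, and the C1 epimer derived from (5S)-8 is separated here by chromatography as a diastereomer.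

Step 8
Reactants: 10 (4S,8aR)-3-[(tert-butyldimethylsilyl)oxy]-6,8a-dimethyl-1,2,4,5,8,8a-hexahydroazulen-4-ol
Product: 11 (3aR,8S,8aS)-8-hydroxy-3a,6-dimethyl-3,3a,4,7,8,8a-hexahydroazulen-1(2H)-one
Conditions: Bu4NF, AcOH, THF, −20 → 0 °C
Reagents that add atoms: none
Why: Fluoride cleavage of the silyl enol ether followed by kinetic protonation of the enol at C5 under acetic acid buffering (which suppresses β-elimination of the C6 hydroxyl) should give the trans ring fusion, because on the cycloheptene chair, where the fused cyclopentene holds C2 in the enol plane, the C1 methyl is pseudo-axial and screens the β face so that the proton enters on the α face.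

Step 9
Reactants: 11 (3aR,8S,8aS)-8-hydroxy-3a,6-dimethyl-3,3a,4,7,8,8a-hexahydroazulen-1(2H)-one
Product: 12 (1R,3aR,8S,8aS)-3a,6-dimethyl-1-(propan-2-yl)-1,2,3,3a,4,7,8,8a-octahydroazulene-1,8-diol
Conditions: i-PrMgCl (3 equiv), CeCl3, THF, −78 °C; aq. NH4Cl
Reagents that add atoms: isopropylmagnesium chloride, CC(C)[Mg]Cl
Why: 1,2-Addition of the weakly basic isopropylcerium reagent to the cyclopentanone should occur from the α face, anti to the C6 carbon on C5 and to the C1 methyl, which both lie on the β face, giving the 4β-hydroxy-4α-isopropyl centre without enolisation at C5.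

Step 10
Reactants: 12 (1R,3aR,8S,8aS)-3a,6-dimethyl-1-(propan-2-yl)-1,2,3,3a,4,7,8,8a-octahydroazulene-1,8-diol
Product: 13 8α,9α-epoxide of 12 (1R,4R,5S,6S,8R,9S in the C1–C10 numbering)
Conditions: VO(acac)2 (5 mol %), t-BuOOH, toluene, 0 °C → rt
Reagents that add atoms: tert-butyl hydroperoxide, CC(C)(C)OO
Why: Hydroxyl-directed vanadium-catalysed epoxidation should deliver oxygen to C8=C9 on the face syn to the homoallylic C6 hydroxyl, which is also the face opposite the angular methyl, giving the 8α,9α-epoxide, the tertiary C4 hydroxyl being too remote to compete.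

Step 11
Reactants: 13 8α,9α-epoxide of 12; 14 3,4-dimethoxybenzoyl chloride
Product: 15 CNP0251065.1, the C6 3,4-dimethoxybenzoate of 13
Conditions: Et3N, DMAP (cat.), CH2Cl2, 0 °C → rt
Reagents that add atoms: none
Why: DMAP-catalysed acylation should esterify the secondary C6 hydroxyl only, since the tertiary C4 hydroxyl is unreactive under these conditions and the epoxide survives the buffered, non-acidic medium.

Compound list
1 | ethyl acetoacetate | CCOC(=O)CC(C)=O | starting material
2 | ethyl (2E)-4-bromo-3-methylbut-2-enoate | CCOC(=O)/C=C(\C)CBr | starting material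
3 | diethyl (2E)-3-methyl-6-oxooct-2-enedioate | CCOC(=O)CC(=O)CC/C(C)=C/C(=O)OCC | intermediate
4 | rac-ethyl 2-(2-ethoxy-2-oxoethyl)-2-methyl-5-oxocyclopentane-1-carboxylate (racemic at C1 of the target numbering; C5 epimers and enol) | CCOC(=O)CC1(C)CCC(=O)C1C(=O)OCC | intermediate
5 | rac-ethyl 2-[(tert-butyldimethylsilyl)oxy]-5-(2-ethoxy-2-oxoethyl)-5-methylcyclopent-1-ene-1-carboxylate | CCOC(=O)CC1(C)CCC(O[Si](C)(C)C(C)(C)C)=C1C(=O)OCC | intermediate
6 | rac-2-{3-[(tert-butyldimethylsilyl)oxy]-2-(hydroxymethyl)-1-methylcyclopent-2-en-1-yl}ethan-1-ol | OCCC1(C)CCC(O[Si](C)(C)C(C)(C)C)=C1CO | intermediate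
7 | rac-2-[(tert-butyldimethylsilyl)oxy]-5-methyl-5-(2-oxoethyl)cyclopent-1-ene-1-carbaldehyde | O=CCC1(C)CCC(O[Si](C)(C)C(C)(C)C)=C1C=O | intermediate
8 | rac-2-[(tert-butyldimethylsilyl)oxy]-5-methyl-5-(prop-2-en-1-yl)cyclopent-1-ene-1-carbaldehyde | C=CCC1(C)CCC(O[Si](C)(C)C(C)(C)C)=C1C=O | intermediate
9 | (1S)-1-[(5R)-2-[(tert-butyldimethylsilyl)oxy]-5-methyl-5-(prop-2-en-1-yl)cyclopent-1-en-1-yl]-3-methylbut-3-en-1-ol (carried with its (5S) diastereomer until step 7) | C=C(C)C[C@H](O)C1=C(O[Si](C)(C)C(C)(C)C)CC[C@]1(C)CC=C | intermediate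
10 | (4S,8aR)-3-[(tert-butyldimethylsilyl)oxy]-6,8a-dimethyl-1,2,4,5,8,8a-hexahydroazulen-4-ol | CC1=CC[C@@]2(C)CCC(O[Si](C)(C)C(C)(C)C)=C2[C@@H](O)C1 | intermediate
11 | (3aR,8S,8aS)-8-hydroxy-3a,6-dimethyl-3,3a,4,7,8,8a-hexahydroazulen-1(2H)-one (trans-fused) | CC1=CC[C@@]2(C)CCC(=O)[C@@H]2[C@@H](O)C1 | intermediate
12 | (1R,3aR,8S,8aS)-3a,6-dimethyl-1-(propan-2-yl)-1,2,3,3a,4,7,8,8a-octahydroazulene-1,8-diol | CC1=CC[C@@]2(C)CC[C@@](O)(C(C)C)[C@@H]2[C@@H](O)C1 | intermediate
13 | 8α,9α-epoxide of 12 (1R,4R,5S,6S,8R,9S in the C1–C10 numbering) | O[C@H]2C[C@@]3(C)O[C@H]3C[C@@]3(C)CC[C@@](O)(C(C)C)[C@H]23 | intermediate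
14 | 3,4-dimethoxybenzoyl chloride | COc1ccc(cc1OC)C(Cl)=O | starting material
15 | CNP0251065.1, the C6 3,4-dimethoxybenzoate of 13 | COc1ccc(C(=O)O[C@H]2C[C@@]3(C)O[C@H]3C[C@@]3(C)CC[C@@](O)(C(C)C)[C@H]23)cc1OC | target

Total steps: 11. Longest linear sequence: 11 steps (1 and 2 to 15; 14 enters in the last step).

Steps most likely to fail

Step 1. The conjugate ring closure onto the β,β-disubstituted enoate may be slow or may revert, leaving open-chain material, or the enolate oxygen may close the ring instead. The fallback sets out from 3, isolated by quenching the alkylation cold. Photodeconjugation (254 nm, MeCN) would move the double bond out of conjugation to give diethyl 3-methylidene-6-oxooctanedioate F1. Ph3PAuCl/AgOTf (catalytic, toluene, 80 °C) would then add the β-keto ester C5–H across the 1,1-disubstituted alkene in the Markovnikov sense (5-exo, the alkene CH2 becoming the C1 methyl), an irreversible Conia-ene-type hydroalkylation. The fallback returns to the route at 4.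

Step 8. Protonation of the enol at C5 may show poor facial selectivity and give the cis ring fusion. The fallback sets out from 8 and places the C6 hydroxyl on the β face first, so that two pseudo-axial groups screen that face.
- The enantiomeric borane, (+)-B-(2-methylallyl)diisopinocampheylborane, would give (1R)-1-[(5R)-2-[(tert-butyldimethylsilyl)oxy]-5-methyl-5-(prop-2-en-1-yl)cyclopent-1-en-1-yl]-3-methylbut-3-en-1-ol F2, whose (5S) diastereomer is removed after metathesis.
- Ring-closing metathesis would give (4R,8aR)-3-[(tert-butyldimethylsilyl)oxy]-6,8a-dimethyl-1,2,4,5,8,8a-hexahydroazulen-4-ol F3, in which the C6 hydroxyl and the C1 methyl are both pseudo-axial on the β face.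
- Buffered Bu4NF would give (3aR,8R,8aS)-8-hydroxy-3a,6-dimethyl-3,3a,4,7,8,8a-hexahydroazulen-1(2H)-one F4.
- i-PrMgCl/CeCl3 would give (1R,3aR,8R,8aS)-3a,6-dimethyl-1-(propan-2-yl)-1,2,3,3a,4,7,8,8a-octahydroazulene-1,8-diol F5.
- Mitsunobu esterification (PPh3, diisopropyl azodicarboxylate, 3,4-dimethoxybenzoic acid) would invert C6 and give (1R,3aR,8S,8aS)-1-hydroxy-3a,6-dimethyl-1-(propan-2-yl)-1,2,3,3a,4,7,8,8a-octahydroazulen-8-yl 3,4-dimethoxybenzoate F6.
- mCPBA (NaHCO3, CH2Cl2) should epoxidise C8=C9 from the α face, anti to the angular methyl, and the fallback returns to the route at 15.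

Step 9. The secondary organometallic may reduce the ketone by β-hydride transfer, enolise C5, or open the β-hydroxy ketone by retro-aldol cleavage. The fallback sets out from 11. CH2=C(CH3)MgBr/CeCl3 (THF, −78 °C), a smaller sp2 nucleophile that cannot transfer hydride, would give (1S,3aR,8S,8aS)-3a,6-dimethyl-1-(prop-1-en-2-yl)-1,2,3,3a,4,7,8,8a-octahydroazulene-1,8-diol F7. H2 with RhCl(PPh3)3 would then saturate the 1,1-disubstituted alkene in preference to the trisubstituted ring alkene. The fallback returns to the route at 12.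

Further compounds
F1 | step 1 | diethyl 3-methylidene-6-oxooctanedioate | CCOC(=O)CC(=C)CCC(=O)CC(=O)OCC
F2 | step 8 | (1R)-1-[(5R)-2-[(tert-butyldimethylsilyl)oxy]-5-methyl-5-(prop-2-en-1-yl)cyclopent-1-en-1-yl]-3-methylbut-3-en-1-ol | C=C(C)C[C@@H](O)C1=C(O[Si](C)(C)C(C)(C)C)CC[C@]1(C)CC=C
F3 | step 8 | (4R,8aR)-3-[(tert-butyldimethylsilyl)oxy]-6,8a-dimethyl-1,2,4,5,8,8a-hexahydroazulen-4-ol | CC1=CC[C@@]2(C)CCC(O[Si](C)(C)C(C)(C)C)=C2[C@H](O)C1
F4 | step 8 | (3aR,8R,8aS)-8-hydroxy-3a,6-dimethyl-3,3a,4,7,8,8a-hexahydroazulen-1(2H)-one | CC1=CC[C@@]2(C)CCC(=O)[C@@H]2[C@H](O)C1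
F5 | step 8 | (1R,3aR,8R,8aS)-3a,6-dimethyl-1-(propan-2-yl)-1,2,3,3a,4,7,8,8a-octahydroazulene-1,8-diol | CC1=CC[C@@]2(C)CC[C@@](O)(C(C)C)[C@@H]2[C@H](O)C1
F6 | step 8 | (1R,3aR,8S,8aS)-1-hydroxy-3a,6-dimethyl-1-(propan-2-yl)-1,2,3,3a,4,7,8,8a-octahydroazulen-8-yl 3,4-dimethoxybenzoate | COc1ccc(C(=O)O[C@H]2CC(C)=CC[C@@]3(C)CC[C@@](O)(C(C)C)[C@H]23)cc1OC
F7 | step 9 | (1S,3aR,8S,8aS)-3a,6-dimethyl-1-(prop-1-en-2-yl)-1,2,3,3a,4,7,8,8a-octahydroazulene-1,8-diol | CC1=CC[C@@]2(C)CC[C@@](O)(C(C)=C)[C@@H]2[C@@H](O)C1
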